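**Plan**
1. Labels: unit A is the 1-methylquinolin-2-one whose C3 bears Ca, the CH carrying the 2-methylprop-1-enyl group. Unit B is the 2,2,6-trimethylpyrano[3,2-c]quinolin-5-one whose C4 is Cb and whose C3 is Cc, the O-bearing CH. The target is CaR, CbS, CcS.
2. Retrosynthetic cuts, in order: the isobutenyl C=C (Wittig, back to Ca–CHO); the Ca–Cb bond of the central dihydropyran (ring closure); the aryl ether O4(unit A)–Cc (addition–elimination); the pyran of unit B (Knoevenagel/oxa-6π).
3. Forward order: pyran of unit B; epoxidation and methanolysis of its olefin; ether link to unit A; enol ether; closure of the central pyran through Ca–Cb; olefination last.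
4. Enabling feature: Cb is C4 of the pyranoquinolinone, one bond from C4a=C10b–O1, so a leaving group there ionises to a vinylogous oxocarbenium ion. Ca, made the β-carbon of an enol ether on C3 of unit A, lies six atoms round from it through O4–C4=C3 of unit A.
5. Stereochemistry: Cc from a Jacobsen–Katsuki epoxidation, carried through untouched; Cb from attack syn to the Cc oxygen (cis fusion); Ca from the cyclisation and the thermodynamic preference of the epimerisable aldehyde.

Key step: step 6

Assumption: the (S,S)-catalyst is taken to give the (3S,4S)-oxide, as it does with 2,2-dimethylchromenes (otherwise the (R,R)-catalyst is used). The C4 configuration of 8 and the E/Z geometry of 10 are immaterial, because both are erased in step 6.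

Step 1
Reactants: 1 4-hydroxy-1-methylquinolin-2(1H)-one; 2 3-methylbut-2-enal
Product: 4 N-methylflindersine (2,2,6-trimethyl-2H-pyrano[3,2-c]quinolin-5(6H)-one), via quinone methide 3 (not isolated)
Conditions: pyridine, 110 °C
Reagents that add atoms: none
Why: Knoevenagel condensation at the enolic C3 gives quinone methide 3, whose oxa-6π electrocyclisation onto the C4 carbonyl closes the 2H-pyran (the established entry to pyrano[3,2-c]quinolinones); no stereocentre is formed.

Step 2
Reactants: 1 4-hydroxy-1-methylquinolin-2(1H)-one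
Product: 6 4-chloro-1-methyl-2-oxo-1,2-dihydroquinoline-3-carbaldehyde, via iminium chloride 5 (not isolated)
Conditions: POCl3, DMF, 0 → 70 °C; then ice-water
Reagents that add atoms: N,N-dimethylformamide CN(C)C=O; phosphoryl chloride O=P(Cl)(Cl)Cl; water O
Why: Vilsmeier–Haack reaction, which formylates C3 and exchanges the vinylogous acid OH for chloride (the standard conversion of 4-hydroxy-2-quinolones into 4-chloro-3-formyl-2-quinolones), iminium salt 5 being hydrolysed on work-up.

Step 3
Reactants: 4 N-methylflindersine
Product: 8 (3S,4R)-3-hydroxy-4-methoxy-2,2,6-trimethyl-3,4-dihydro-2H-pyrano[3,2-c]quinolin-5(6H)-one, via epoxide 7 (not isolated)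
Conditions: (S,S)-[Mn(salen)Cl] (salen = N,N′-bis(3,5-di-tert-butylsalicylidene)cyclohexane-1,2-diaminate, 4 mol %), 4-phenylpyridine N-oxide, aq NaOCl (pH 11), CH2Cl2, 0 °C; organic phase dried, then MeOH, PPTS (cat.), 0 °C
Reagents that add atoms: sodium hypochlorite [Na+].[O-]Cl; methanol CO
Why: Jacobsen–Katsuki epoxidation of the cis-disubstituted, aryl-conjugated olefin (the 2,2-dimethylchromene substrate class) should set Cc as S by oxygen delivery to one enantioface, and acid-catalysed methanolysis then opens the labile epoxide at benzylic C4 with inversion without touching the C3–O bond.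

Step 4
Reactants: 8 (3S,4R)-3-hydroxy-4-methoxy-2,2,6-trimethyl-3,4-dihydro-2H-pyrano[3,2-c]quinolin-5(6H)-one; 6 4-chloro-1-methyl-2-oxo-1,2-dihydroquinoline-3-carbaldehyde
Product: 9 4-{[(3S,4R)-4-methoxy-2,2,6-trimethyl-5-oxo-3,4,5,6-tetrahydro-2H-pyrano[3,2-c]quinolin-3-yl]oxy}-1-methyl-2-oxo-1,2-dihydroquinoline-3-carbaldehyde
Conditions: NaH, THF, 0 °C; then 6, 0 °C → rt
Reagents that add atoms: none
Why: Nucleophilic aromatic substitution by addition–elimination at a vinylogous acid chloride: the sodium alkoxide of 8 adds to C4 of 6, activated by the ortho formyl group and the lactam carbonyl, and chloride leaves; the C–O bond at Cc is not involved, so its configuration is retained.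

Step 5
Reactants: 9 the ether aldehyde from step 4
Product: 10 (3S,4R)-4-methoxy-3-({3-[(E)-2-methoxyethenyl]-1-methyl-2-oxo-1,2-dihydroquinolin-4-yl}oxy)-2,2,6-trimethyl-3,4-dihydro-2H-pyrano[3,2-c]quinolin-5(6H)-one (E/Z mixture; E drawn)
Conditions: MeOCH2PPh3Cl, KHMDS, THF, 0 °C; then 9, −78 → 0 °C
Reagents that add atoms: (methoxymethyl)triphenylphosphonium chloride COC[P+](c1ccccc1)(c1ccccc1)c1ccccc1.[Cl-]
Why: Wittig methoxymethylenation of the aryl aldehyde gives the enol ether that serves both as the carbon nucleophile of step 6 and as the masked Ca–CHO; no stereocentre is affected and both alkene isomers are usable.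

Step 6
Reactants: 10 the bis-methoxy enol ether from step 5
Product: 13 (CaR,CbS,CcS)-heptacyclic aldehyde (target skeleton with CHO on Ca), via benzylic cation 11 (not isolated), via dimethyl acetal 12 (not isolated)
Conditions: TMSOTf (20 mol %), 4 Å MS, CH2Cl2, −78 → −40 °C; then 1 M HCl, THF, 0 °C → rt
Reagents that add atoms: water O
Why: TMSOTf ionises the benzylic 4-methoxy group of unit B to cation 11 (charge spread over C4, C4a=C10b and O1), the enol ether carbon bonded to C3 of unit A (β to OMe, hence the nucleophilic terminus) attacks C4, and the resulting methyl oxocarbenium ion takes back the methoxide held as TMSOMe, which regenerates TMSOTf and makes the event a catalytic isomerisation of 10 to acetal 12, hydrolysed to 13 on acidic work-up. The closest known reaction type is the Lewis-acid-mediated SN1 alkylation of enol ethers (Mukaiyama-type, Prins-type) by 4-alkoxychroman and flavan-4-yl cations. The one ring formed, the central dihydropyran (O4, C4 and C3 of unit A, Ca, Cb, Cc), closes in 6-(enolexo)-exo-trig mode. Cb is controlled by Cc: the nucleophile hangs from the Cc oxygen and must attack the planar cation pseudo-axially from the face carrying that oxygen, which gives the cis ring fusion; Ca is set in a chair-like transition state and, being α to the aldehyde, can equilibrate during hydrolysis to the epimer with its substituent anti to the unit B bond at Cb, the other epimer suffering either a syn-diaxial clash with the CMe2 carbon or peri strain against both lactam carbonyls. The step needs C-attack through the aryl-bearing enol ether carbon (secured by OMe polarisation and six- over seven-membered closure) and no loss of the Cc proton from 11 (secured by low temperature, a non-basic medium and fast intramolecular capture).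

Step 7
Reactants: 13 the heptacyclic aldehyde from step 6
Product: 14 CNP0107253.2 (CaR,CbS,CcS)
Conditions: iPrPPh3I, KHMDS, THF, 0 °C; then 13, −78 → 0 °C
Reagents that add atoms: isopropyltriphenylphosphonium iodide CC(C)[P+](c1ccccc1)(c1ccccc1)c1ccccc1.[I-]
Why: Wittig olefination with the non-stabilised isopropylidene ylide turns CHO into the 2-methylprop-1-enyl group; no new stereocentre is formed, and Ca, should it enolise, is expected to return to the favoured anti configuration.

**Compound list**
1 | 4-hydroxy-1-methylquinolin-2(1H)-one | Cn1c(=O)cc(O)c2ccccc12 | starting material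
2 | 3-methylbut-2-enal | CC(C)=CC=O | starting material
3 | (E)-1-methyl-3-(3-methylbut-2-en-1-ylidene)quinoline-2,4(1H,3H)-dione (quinone methide) | CC(C)=C/C=C1/C(=O)N(C)c2ccccc2C1=O | intermediate
4 | N-methylflindersine, 2,2,6-trimethyl-2H-pyrano[3,2-c]quinolin-5(6H)-one | CC1(C)C=Cc2c(O1)c1ccccc1n(C)c2=O | intermediate
5 | N-[(4-chloro-1-methyl-2-oxo-1,2-dihydroquinolin-3-yl)methylidene]-N-methylmethanaminium chloride | C[N+](C)=Cc1c(Cl)c2ccccc2n(C)c1=O.[Cl-] | intermediate
6 | 4-chloro-1-methyl-2-oxo-1,2-dihydroquinoline-3-carbaldehyde | O=Cc1c(Cl)c2ccccc2n(C)c1=O | intermediate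
7 | (3S,4S)-3,4-epoxy-2,2,6-trimethyl-3,4-dihydro-2H-pyrano[3,2-c]quinolin-5(6H)-one | O1[C@H]2[C@@H]1c1c(c3ccccc3n(C)c1=O)OC2(C)C | intermediate
8 | (3S,4R)-3-hydroxy-4-methoxy-2,2,6-trimethyl-3,4-dihydro-2H-pyrano[3,2-c]quinolin-5(6H)-one | O[C@H]1[C@H](OC)c2c(c3ccccc3n(C)c2=O)OC1(C)C | intermediate
9 | 4-{[(3S,4R)-4-methoxy-2,2,6-trimethyl-5-oxo-3,4,5,6-tetrahydro-2H-pyrano[3,2-c]quinolin-3-yl]oxy}-1-methyl-2-oxo-1,2-dihydroquinoline-3-carbaldehyde | O=Cc1c(O[C@H]2[C@H](OC)c3c(c4ccccc4n(C)c3=O)OC2(C)C)c2ccccc2n(C)c1=O | intermediate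
10 | (3S,4R)-4-methoxy-3-({3-[(E)-2-methoxyethenyl]-1-methyl-2-oxo-1,2-dihydroquinolin-4-yl}oxy)-2,2,6-trimethyl-3,4-dihydro-2H-pyrano[3,2-c]quinolin-5(6H)-one | CO/C=C/c1c(O[C@H]2[C@H](OC)c3c(c4ccccc4n(C)c3=O)OC2(C)C)c2ccccc2n(C)c1=O | intermediate
11 | (3S)-3-({3-[(E)-2-methoxyethenyl]-1-methyl-2-oxo-1,2-dihydroquinolin-4-yl}oxy)-2,2,6-trimethyl-5-oxo-3,4,5,6-tetrahydro-2H-pyrano[3,2-c]quinolin-4-ylium triflate (benzylic cation at Cb) | CO/C=C/c1c(O[C@H]2[CH+]c3c(c4ccccc4n(C)c3=O)OC2(C)C)c2ccccc2n(C)c1=O.[O-]S(=O)(=O)C(F)(F)F | intermediate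
12 | dimethyl acetal of 13: cis-fused bis-pyran with CH(OMe)2 on Ca; Ca R, Cb S, Cc S | COC(OC)[C@H]1c2c(c3ccccc3n(C)c2=O)O[C@H]2[C@@H]1c1c(c3ccccc3n(C)c1=O)OC2(C)C | intermediate
13 | heptacyclic aldehyde: the dihydropyran of unit B cis-fused across C3(Cc)–C4(Cb) to a second dihydropyran made of O4, C4, C3 of unit A and Ca; CHO on Ca; Ca R, Cb S, Cc S; H on Ca trans to H on Cb, H on Cb cis to H on Cc | O=C[C@H]1c2c(c3ccccc3n(C)c2=O)O[C@H]2[C@@H]1c1c(c3ccccc3n(C)c1=O)OC2(C)C | intermediate
14 | CNP0107253.2: as 13 with 2-methylprop-1-enyl on Ca; Ca R, Cb S, Cc S | CC(C)=C[C@H]1c2c(c3ccccc3n(C)c2=O)O[C@H]2[C@@H]1c1c(c3ccccc3n(C)c1=O)OC2(C)C | target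

**Step count**
Total steps: 7. Longest linear sequence: 6 (steps 1, 3, 4, 5, 6, 7); step 2 is a one-step side branch.

**Steps most likely to fail**

Step 6. The risks are loss of the Cc proton from the cation (erosion of configuration at Cc), protonation of the enol ether before the methoxy group ionises, and kinetic formation of the wrong Ca epimer. The fallback sets out from 10 and returns at 13. The enol ether of 10 is hydrolysed under neutral conditions (Hg(OAc)2, THF–H2O; then aq KI) to 2-(4-{[(3S,4R)-4-methoxy-2,2,6-trimethyl-5-oxo-3,4,5,6-tetrahydro-2H-pyrano[3,2-c]quinolin-3-yl]oxy}-1-methyl-2-oxo-1,2-dihydroquinolin-3-yl)acetaldehyde F1. The same bond is then closed by enamine catalysis: 5-benzyl-2,2,3-trimethylimidazolidin-4-one trifluoroacetate (20 mol %) with In(OTf)3 (10 mol %) in CH2Cl2 at 0 °C. The neutral enamine of F1 captures the transiently ionised benzylic centre (organocatalytic SN1-type α-alkylation of an aldehyde) under much less acidic conditions and gives 13 directly.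

Step 4. The risks are slow addition–elimination, because the alkoxide oxygen on C3 of 8 is flanked by the gem-dimethyl carbon, and competing attack at the formyl group. The fallback sets out from 8 and 6 and returns at 9. The ether bond is made by palladium-catalysed C–O cross-coupling (Pd2(dba)3, tBuBrettPhos, Cs2CO3, toluene, 80 °C), in which the C–O bond forms by reductive elimination at the metal and not by attack on the ring carbon. It makes no new compound (none, F0).

Step 7. The risks are enolisation of the α-aryl, α-branched aldehyde by the basic, hindered ylide, giving incomplete olefination and scrambling at Ca. The fallback sets out from 13 and returns at 14. Non-basic dibromo-olefination (CBr4, PPh3, 2,6-lutidine, CH2Cl2, 0 °C; Corey–Fuchs first stage) gives the 1,1-dibromoalkene on Ca, F2. Twofold Negishi methylation (Me2Zn, Pd(PtBu3)2, THF, rt → 50 °C) then installs both methyl groups.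

Further compounds
F1 | step 6 | 2-(4-{[(3S,4R)-4-methoxy-2,2,6-trimethyl-5-oxo-3,4,5,6-tetrahydro-2H-pyrano[3,2-c]quinolin-3-yl]oxy}-1-methyl-2-oxo-1,2-dihydroquinolin-3-yl)acetaldehyde | O=CCc1c(O[C@H]2[C@H](OC)c3c(c4ccccc4n(C)c3=O)OC2(C)C)c2ccccc2n(C)c1=O
F0 | step 4 | none | none
F2 | step 7 | 1,1-dibromoalkene of 13 (CH=CBr2 on Ca; Ca S, Cb S, Cc S) | BrC(Br)=C[C@H]1c2c(c3ccccc3n(C)c2=O)O[C@H]2[C@@H]1c1c(c3ccccc3n(C)c1=O)OC2(C)C
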